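The readings stem from a simulated flask on assumed constants, and the scatter is random.

When you read the north flask at 50.0 h, its two products add up to 21.0%, after 17.0% at 20.0 h.

| setting | north | south | flask |
|---|---|---|---|
| left-handed substrate | 20 mM | 20 mM | 20 mM |
| right-handed substrate | 20 mM | 20 mM | 20 mM |
| reagent | 50 mM | 50 mM | 50.0 mM |
| free catalyst | 100 µM | 100 µM | 100 µM |
| racemization catalyst | 10 µM | 6.7 µM | 10 µM |
| impurity | 65 µM | 65 µM | 65 µM |
| remark | the very flask that is asked about, followed so far | run made earlier |  |
| time |  |  | 10 d |

- north (time / h: left-handed product / %, right-handed product / %): 4.00: 4, 0; 8.00: 4, 4; 20.0: 9, 8; 50.0: 13, 8
- south (time / d: left-handed product / %, right-handed product / %): 1.04: 10, 8; 2.08: 14, 8; 3.00: 21, 11; 4.00: 26, 15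

(standard deviation of a reading: 2 percentage points)

- free catalyst is single-handed; left-handed substrate and right-handed substrate are mirror images of each other, charged as a racemate, each of them at the stated concentration
- the numbers in the tables scatter with a standard deviation of 2 percentage points
- an excess is the difference of the two amounts in percent of their sum
- an excess is below zero if the other one leads

- left-handed product and right-handed product together, in percent of the left-handed substrate and right-handed substrate charged together, at 10 d
- excess of left-handed product over right-handed product in the product at 10 d
- whether the exchange between left-handed substrate and right-handed substrate keeps pace with the reaction: how far the product's excess at 10 d gets from its value without exchange to its value with instant exchange (above 80% keeps pace, below 20% hardly takes part, else lags behind)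

Take the fastest rung first. The north total gains 17.0% in its first 20.0 h, then 4 percentage points up to 50.0 h. You read that as free catalyst dying on the impurity. You charge less impurity than catalyst, so the impurity is the limiting reagent of that side reaction. If one takes one, subtract the charges. What stays is the surviving catalyst, 35.0 µM.

The next rung takes days. With the surviving catalyst constant, the substrates and the reagent run down together, one reagent for each product. Take c(reagent) and c(substrates), each as a part of its charge. If the rate follows both, the logarithm of their ratio then climbs in a straight line. The south flask differs from the north flask in racemization catalyst, but its total at 2.08 d sits beside the north total at 50.0 h. From 1.04 d to 4.00 d in the south flask the slope is 0.0294 d⁻¹. Read off scattered readings, that carries the logarithm to 0.307 at 10 d, and your own estimate of the total in the north flask to 64.2%.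

No reading shows a substrate. The exchange gets no rung here.

The forecast says 75%, an excess of 20%, and that the exchange lags behind: “The data barely discriminate these”. Your total lies below its total.

The flask gives 62.6% and an excess of 27.2%, and the exchange keeps pace, 98% of the way.

    reagent + free catalyst + left-handed substrate → free catalyst + left-handed product (k = 72.0 L² mol⁻² min⁻¹)
    reagent + free catalyst + right-handed substrate → free catalyst + right-handed product (k = 41.0 L² mol⁻² min⁻¹)
    left-handed substrate + racemization catalyst ⇌ right-handed substrate + racemization catalyst, rate k3*[racemization catalyst]*[left-handed substrate] forward; the back reaction follows from the equilibrium constant (k = 520 L mol⁻¹ min⁻¹)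
    free catalyst + impurity → spent catalyst A (k = 140 L mol⁻¹ min⁻¹)
    racemization catalyst → spent catalyst B (k = 5.10 × 10⁻⁵ min⁻¹)

With all else held at its charge, the half-life of free catalyst on the impurity path is 0.053 d, against 3.3 d for reagent on the left-handed path. At 1.00 d free catalyst stands at 35.0% of its charge and at 10.0 d still at 35.0%, the share the surviving catalyst gives, 35.0%. Charge 0.26 mM of impurity instead, more than the catalyst, and the subtraction falls below zero: that flask ends with 0% free catalyst and 0.971% product.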